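You have no rate constants for this flask, only two earlier runs at other levels of protic impurity, so the charges and the readings have to do the work.

| setting | Tuesday's | Sunday's | flask |
|---|---|---|---|
| left-handed substrate | 0.20 M | 0.20 M | 0.20 M |
| right-handed substrate | 0.20 M | 0.20 M | 0.20 M |
| partner | 3 equiv | 3 equiv | 3.00 equiv |
| protic impurity | 0.028 M | 0.044 M | 0.0200 M |
| catalyst | 6.8 mol% (in portions, 2) | 6.8 mol% (in portions, 2) | 6.8 mol% (in portions, 2) |
| remark | run made earlier; portions every 1.5 min | run made earlier; portions every 1.5 min | the portions of catalyst follow each other after 1.5 min, the first at the start |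
| time |  |  | 10 min |

| Tuesday's: time / min | Tuesday's: left-handed product / % | Sunday's: time / min | Sunday's: left-handed product / % |
|---|---|---|---|
| 0.667 | 6.9 | 0.667 | 6.9 |
| 1.00 | 9.4 | 1.00 | 9.5 |
| 2.00 | 16.9 | 2.00 | 17.8 |
| 3.00 | 23.9 | 3.00 | 24.0 |
| 5.00 | 31.8 | 5.00 | 30.6 |
| 8.00 | 36.1 | 8.00 | 36.2 |

(each reading ± 0.5 percentage points)

* amount of left-handed product in percent of the left-handed substrate and right-handed substrate together charged, at 30 s, 2.5 min and 10 min

Suppose each molecule of protic impurity destroys one of partner. The impurity share, which is [protic impurity] divided by the [partner] charged, then comes to 3.33% in the new flask. In words, it is the part of the partner charge that the impurity can take. It was 4.67% on Tuesday's run and 7.33% on Sunday's. Yet at 8.00 min those runs read 36.1% and 36.2%, a gap smaller than the scatter of 0.5 percentage points. The new flask lies 1.3 points below Tuesday's share, a smaller step than the 2.7 points between the two runs, so I expect it to follow their curve.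

One number is not enough, though, since the share gives no shape to that curve, and the shape must come from the readings. Scaling the first Tuesday reading back in proportion gives 5.17% at 30 s. The mean of the readings on both sides gives 20.6% at 2.5 min, and at 10 min I expect slightly more than the last readings.

The forecast gives 5.3%, 20.8% and 38%, slightly above mine at the two early times, judging that “at these levels the impurity has no visible effect”.

The flask gives 5.63%, 21.9% and 38.2%, so the forecast holds within its tolerance.

    partner + catalyst + left-handed substrate → catalyst + left-handed product (k = 1.10 M⁻² s⁻¹)
    partner + catalyst + right-handed substrate → catalyst + right-handed product (k = 0.0450 M⁻² s⁻¹)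
    2 partner → homo dimer (k = 0.00340 M⁻¹ s⁻¹)
    partner → decomposed reagent (k = 0.00110 s⁻¹)
    partner + protic impurity → quenched reagent (k = 0.220 M⁻¹ s⁻¹)

From Sunday's run to this flask the share falls by 4 points, and left-handed product at 5.00 min stands at 31.7% against the 30.6% read then. Partner used for left-handed product, over partner lost to decomposed reagent, is 1.7 at 2.12 min. That ratio falls to 0.64 at 10.0 min, when 11% of the partner charge remains.

The readings were computed for an exercise, noise included.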